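| flask | solid substrate | enzyme | remark | time |
|---|---|---|---|---|
| summer | 3.5 mM | 0.01 mol% (in portions, 2) | run made earlier; portions every 15 min |  |
| dusk | 17 mM | 0.01 mol% (in portions, 2) | run made earlier; portions every 15 min |  |
| winter | 11 mM | 0.014 mol% (in portions, 2) | run made earlier; portions every 15 min |  |
| Friday's | 11 mM | 0.01 mol% (in portions, 2) | the portions of enzyme follow each other after 15 min, the first at the start | 40 min |
| Monday's | 11 mM | 0.03 mol% (in portions, 2) | the portions of enzyme follow each other after 30 min, the first at the start | 40 min |
| Sunday's | 3.0 mM | 0.015 mol% (in portions, 2) | the portions of enzyme follow each other after 5.0 min, the first at the start | 40 min |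
| Saturday's | 15 mM | 0.006 mol% (in portions, 2) | the portions of enzyme follow each other after 25 min, the first at the start | 40 min |

| run | time / min | product / % | solid substrate / % |
|---|---|---|---|
| summer | 6.00 | 4.8 | 0 |
| summer | 12.0 | 9.8 | 0 |
| summer | 15.0 | 11.8 | 0 |
| summer | 25.0 | 27.7 | 0.4 |
| summer | 30.0 | 34.1 | 0 |
| summer | 40.0 | 44.1 | 0 |
| dusk | 6.00 | 4.9 | 63.7 |
| dusk | 12.0 | 12.8 | 43.0 |
| dusk | 15.0 | 17.7 | 33.9 |
| dusk | 25.0 | 43.2 | 10.9 |
| dusk | 30.0 | 54.3 | 0.3 |
| dusk | 40.0 | 69.2 | 0 |
| winter | 8.00 | 11.3 | 31.9 |
| winter | 15.0 | 24.9 | 1.0 |
| winter | 25.0 | 56.1 | 0 |
| winter | 30.0 | 65.3 | 0 |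
| winter | 40.0 | 79.5 | 0.1 |

(scatter of a reading: 0.5 percentage points)

- as a solid, counted per litre of solution: solid substrate
- at the start none of the solid substrate is in solution
- what has only dissolved of solid substrate counts as not reacted

- all flasks from highest to lowest amount of product, in percent of the solid substrate charged, at 40 min (Friday's / Monday's / Sunday's / Saturday's)
- the amount of product, in percent of the solid substrate charged of the flask you put first, at 40 min
- the amount of product, in percent of the solid substrate charged of the flask you put last, at 40 min

- Start with an easy step: follow one molecule of solid substrate. Each minute it either waits, as solid or dissolved, or goes to product, and at a fixed c(solid substrate) I take its chance of going to be in proportion to the enzyme present, the pseudo-first-order picture.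
- So count on an enzyme clock, in minutes at winter's loading of 0.014 mol%. For two equal portions, read after the second, a flask's clock is its loading over winter's, times the time less half the interval. At 40 min, Monday's clock reads 53.6 min and Friday's 23.2 min.
- Winter has the same c(solid substrate) as these two flasks, 11 mM, and its 79.5 % of product gives 0.0488 min⁻¹. This is the turnover chance, the share of waiting molecules that goes to product per clock minute.
- The chance is read at a fixed c(solid substrate). Summer, at 3.5 mM, reads 0.0251 min⁻¹, about half of winter's, and dusk, at 17 mM, reads 0.0507 min⁻¹. I use summer's for Sunday's and dusk's for Saturday's.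
- In this picture the share still waiting falls exponentially with chance times clock. My reckoning therefore gives Monday's 92.7 %, Friday's 67.8 %, Sunday's 63.5 % and Saturday's 45.0 %.
- At a fixed loading, don't delay a second portion: on Friday's interval of 15 min, Monday's loading would read 69.6 min on the clock, more than the 53.6 min it reads on its own interval of 30 min. Don't stop a flask when its solid is gone either: summer's solid read 0 % at 30.0 min, yet its product rose from 34.1 % to 44.1 % by 40.0 min.
- The forecast gives Monday's > Friday's > Sunday's > Saturday's, with 90 % on top and 49 % last, on grounds such as “The second portion doubles the rate”. Its order is mine, but its top is lower than mine and its low is higher than mine.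

The flask gives Monday's > Friday's > Sunday's > Saturday's, with 90.7 % for Monday's and 46.9 % for Saturday's. Monday's answer has moved by 5 points at 0.024 mol% of enzyme below and 0.041 mol% above. Read back on Monday's clock, the 9.28 % of starting material left gives a chance of 0.0444 min⁻¹, less than winter's 0.0488 min⁻¹.

    solid substrate ⇌ starting material, rate k1*(cs1 - [starting material]) while solid is left; crystals form when [starting material] > cs1 (solubility = 11.0 mM, k = 0.00222 s⁻¹)
    starting material + enzyme → product + enzyme, rate k2*[starting material]*[enzyme]/(1 + ([starting material]/Km2) + ([product]/Kp2)) (17.4 mM, 8.16 mM, k = 1110 M⁻¹ s⁻¹)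

A neighbouring flask, Monday's recipe with 0.018 mol% of enzyme, has a clock of 32.1 min, so winter's chance gives 79.1 % of product at 40 min. Computed, that flask holds 77.6 % of product.

All runs were generated by integration on assumed constants; the scatter is artificial.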